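## Retrosynthetic overview

1. Target ⇐ global O‑demethylation of its hexamethyl ether ⇐ oxidation of the C3=C4 alkene of unit B (the trione half) to the 3,4‑dione.
2. Quinone–O–C(quaternary) bond ⇐ tertiary alkoxide of an (R)‑2‑ethyl‑2‑hydroxynaphthalen‑1(2H)‑one plus a 2‑chloro‑3‑ethylnaphthoquinone (addition–elimination; no bond at the stereocentre is broken).
3. Key C–C bond (C1–C2 of unit B, the only stereocentre) ⇐ enantioselective carbene‑catalysed crossed benzoin: the aldehyde carbon of a keto‑aldehyde acts as an acyl anion toward the ethyl ketone carbon and closes the carbocycle of unit B.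
4. Unit A (the quinone half) ⇐ the same benzoin‑made ring after C2 deoxygenation and O2/base autoxidation to the hydroxyquinone.
5. Keto‑aldehyde ⇐ 2,4,5‑trimethoxybenzaldehyde by directed ortho‑iodination and Heck coupling with pent‑1‑en‑3‑ol.

Assumption: the (5aR,10bS) antipode of the triazolium salt named in step 3 is taken to give the (2R)‑acyloin; if the measured sense is opposite, the commercial mirror‑image salt is used and nothing else changes.

Numbering note: unit B is numbered throughout as the naphthalen‑1(2H)‑one (C1 = former aldehyde carbon, C2 = stereocentre). Compound 8 is divided between steps 4 and 5; lower‑ee mother liquors of 8 go to step 5, where the stereocentre is removed anyway.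

## Route

Step 1
Reactants: 1 2,4,5‑trimethoxybenzaldehyde
Product: 5 2‑iodo‑3,4,6‑trimethoxybenzaldehyde, via lithium α‑amino alkoxide 2 (not isolated), via ortho‑lithiated α‑amino alkoxide 3 (not isolated), via iodinated α‑amino alkoxide 4 (not isolated)
Conditions: LiN(CH3)CH2CH2N(CH3)2 (from N,N,N'‑trimethylethylenediamine and n‑C4H9Li), THF, −20 °C; n‑C4H9Li (3 equiv), −20 °C, 20 h; I2, −78 °C → rt; aq. NH4Cl/Na2S2O3
Reagents that add atoms: iodine, II
Why: Comins directed ortho‑metalation; the in‑situ α‑amino alkoxide delivers n‑C4H9Li to C6, the only position ortho to it and also flanked by the 5‑methoxy group, and iodolysis followed by hydrolysis returns the aldehyde.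

Step 2
Reactants: 5 2‑iodo‑3,4,6‑trimethoxybenzaldehyde; 6 pent‑1‑en‑3‑ol
Product: 7 3,4,6‑trimethoxy‑2‑(3‑oxopentyl)benzaldehyde
Conditions: Pd(OAc)2 (5 mol %), (n‑C4H9)4NCl, NaHCO3, DMF, 60 °C
Reagents that add atoms: none
Why: Jeffery–Heck arylation of an allylic alcohol; after insertion, β‑hydride elimination toward the carbinol gives an enol that tautomerises to the saturated ethyl ketone, and the mild base leaves the aldehyde alone.

Step 3 (key step)
Reactants: 7 3,4,6‑trimethoxy‑2‑(3‑oxopentyl)benzaldehyde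
Product: 8 (2R)‑2‑ethyl‑2‑hydroxy‑5,6,8‑trimethoxy‑3,4‑dihydronaphthalen‑1(2H)‑one
Conditions: (5aR,10bS)‑2‑(pentafluorophenyl)‑5a,10b‑dihydro‑4H,6H‑indeno[2,1‑b][1,2,4]triazolo[4,3‑d][1,4]oxazin‑2‑ium tetrafluoroborate (10 mol %), Et3N (20 mol %), toluene, rt; recrystallise
Reagents that add atoms: none
Why: enantioselective intramolecular crossed aldehyde–ketone benzoin (Enders/Suzuki type); the carbene turns the aldehyde carbon into an acyl‑anion equivalent that attacks the ketone carbon in a six‑membered closure, and the indane‑fused pocket of the catalyst selects one ketone face, setting the tertiary carbinol stereocentre.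

Step 4
Reactants: 8 (2R)‑2‑ethyl‑2‑hydroxy‑5,6,8‑trimethoxy‑3,4‑dihydronaphthalen‑1(2H)‑one
Product: 9 (2R)‑2‑ethyl‑2‑hydroxy‑5,6,8‑trimethoxynaphthalen‑1(2H)‑one
Conditions: DDQ (1.5 equiv), 1,4‑dioxane, 90 °C
Reagents that add atoms: none
Why: DDQ dehydrogenation; benzylic hydride abstraction at C4 is favoured by the ortho and para methoxy groups, proton loss from C3 gives the styrene‑type alkene, and the quaternary C2 blocks aromatisation and is not touched.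

Step 5
Reactants: 8 (2R)‑2‑ethyl‑2‑hydroxy‑5,6,8‑trimethoxy‑3,4‑dihydronaphthalen‑1(2H)‑one
Product: 10 2‑ethyl‑5,6,8‑trimethoxy‑3,4‑dihydronaphthalen‑1(2H)‑one (racemic)
Conditions: SmI2 (2.5 equiv), THF–CH3OH, −78 → 0 °C
Reagents that add atoms: none
Why: SmI2 reductive cleavage of an α‑hydroxy ketone (Molander α‑deoxygenation); the aryl ketyl expels hydroxide and the samarium enolate is protonated.

Step 6
Reactants: 10 2‑ethyl‑5,6,8‑trimethoxy‑3,4‑dihydronaphthalen‑1(2H)‑one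
Product: 11 3‑ethyl‑2‑hydroxy‑5,7,8‑trimethoxynaphthalene‑1,4‑dione
Conditions: O2 (1 atm), potassium tert‑butoxide KOC(CH3)3 (4 equiv), tert‑butanol, 25 °C; then 1 M HCl
Reagents that add atoms: dioxygen, O=O
Why: classical base‑mediated autoxidation of a 2‑alkyl‑1‑tetralone to the 2‑alkyl‑3‑hydroxy‑1,4‑naphthoquinone; the new carbonyl forms at the benzylic carbon and the hydroxyl at the former C3, which gives the required regiochemistry.

Step 7
Reactants: 11 3‑ethyl‑2‑hydroxy‑5,7,8‑trimethoxynaphthalene‑1,4‑dione; 9 (2R)‑2‑ethyl‑2‑hydroxy‑5,6,8‑trimethoxynaphthalen‑1(2H)‑one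
Product: 14 3‑ethyl‑2‑{[(2R)‑2‑ethyl‑5,6,8‑trimethoxy‑1‑oxo‑1,2‑dihydronaphthalen‑2‑yl]oxy}‑5,7,8‑trimethoxynaphthalene‑1,4‑dione, via chloroquinone 12 (not isolated), via sodium alkoxide 13 (not isolated)
Conditions: (a) 11, (COCl)2, DMF (cat.), CH2Cl2, 0 °C → rt, evaporate; (b) 9, NaH (1.0 equiv), THF, 0 °C, then crude 12, 0 °C → rt
Reagents that add atoms: none
Why: Vilsmeier‑type conversion of the vinylogous acid into its vinylogous acid chloride, then addition–elimination of the tertiary alkoxide at C2 of the chloroquinone; only the O–H bond of 9 reacts, so the stereocentre is carried over with retention.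

Step 8
Reactants: 14 3‑ethyl‑2‑{[(2R)‑2‑ethyl‑5,6,8‑trimethoxy‑1‑oxo‑1,2‑dihydronaphthalen‑2‑yl]oxy}‑5,7,8‑trimethoxynaphthalene‑1,4‑dione
Product: 15 3‑ethyl‑2‑{[(2S)‑2‑ethyl‑5,6,8‑trimethoxy‑1,3,4‑trioxo‑1,2,3,4‑tetrahydronaphthalen‑2‑yl]oxy}‑5,7,8‑trimethoxynaphthalene‑1,4‑dione
Conditions: KMnO4 (3 equiv), Ac2O, −5 → 5 °C; aq. NaHSO3 work‑up
Reagents that add atoms: potassium permanganate, [K+].[O-][Mn](=O)(=O)=O
Why: Sharpless permanganate/acetic anhydride oxidation of an alkene to the α‑diketone; the electron‑rich cis styrene‑type C3=C4 reacts while the electron‑poor tetrasubstituted quinone C=C does not, and the descriptor changes from R to S only because the new dione carbon now outranks C1 (same spatial arrangement).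

Step 9
Reactants: 15 3‑ethyl‑2‑{[(2S)‑2‑ethyl‑5,6,8‑trimethoxy‑1,3,4‑trioxo‑1,2,3,4‑tetrahydronaphthalen‑2‑yl]oxy}‑5,7,8‑trimethoxynaphthalene‑1,4‑dione
Product: 16 3‑ethyl‑2‑{[(2S)‑2‑ethyl‑5,6,8‑trihydroxy‑1,3,4‑trioxo‑1,2,3,4‑tetrahydronaphthalen‑2‑yl]oxy}‑5,7,8‑trihydroxynaphthalene‑1,4‑dione (CNP0325426.1)
Conditions: BBr3 (14 equiv), CH2Cl2, −78 → 0 °C; then ice‑water
Reagents that add atoms: none
Why: Lewis‑acid ether cleavage by SN2 of bromide at the six methyl groups (four assisted by peri‑carbonyl chelation); the linking ether has a tertiary carbon flanked by two carbonyls, which can neither ionise nor undergo SN2, so the stereocentre is kept.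

## Compound list

1 | 2,4,5‑trimethoxybenzaldehyde | COc1cc(OC)c(OC)cc1C=O | starting material
2 | lithium {[2‑(dimethylamino)ethyl](methyl)amino}(2,4,5‑trimethoxyphenyl)methanolate (racemic at the aminal carbon) | [Li]OC(N(C)CCN(C)C)c1cc(OC)c(OC)cc1OC | intermediate
3 | lithium {[2‑(dimethylamino)ethyl](methyl)amino}(2‑lithio‑3,4,6‑trimethoxyphenyl)methanolate | [Li]OC(N(C)CCN(C)C)c1c([Li])c(OC)c(OC)cc1OC | intermediate
4 | lithium {[2‑(dimethylamino)ethyl](methyl)amino}(2‑iodo‑3,4,6‑trimethoxyphenyl)methanolate | [Li]OC(N(C)CCN(C)C)c1c(I)c(OC)c(OC)cc1OC | intermediate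
5 | 2‑iodo‑3,4,6‑trimethoxybenzaldehyde | O=Cc1c(I)c(OC)c(OC)cc1OC | intermediate
6 | pent‑1‑en‑3‑ol (racemic) | CCC(O)C=C | starting material
7 | 3,4,6‑trimethoxy‑2‑(3‑oxopentyl)benzaldehyde | CCC(=O)CCc1c(OC)c(OC)cc(OC)c1C=O | intermediate
8 | (2R)‑2‑ethyl‑2‑hydroxy‑5,6,8‑trimethoxy‑3,4‑dihydronaphthalen‑1(2H)‑one | CC[C@@]1(O)CCc2c(OC)c(OC)cc(OC)c2C1=O | intermediate
9 | (2R)‑2‑ethyl‑2‑hydroxy‑5,6,8‑trimethoxynaphthalen‑1(2H)‑one | CC[C@@]1(O)C=Cc2c(OC)c(OC)cc(OC)c2C1=O | intermediate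
10 | 2‑ethyl‑5,6,8‑trimethoxy‑3,4‑dihydronaphthalen‑1(2H)‑one (racemic) | CCC1CCc2c(OC)c(OC)cc(OC)c2C1=O | intermediate
11 | 3‑ethyl‑2‑hydroxy‑5,7,8‑trimethoxynaphthalene‑1,4‑dione | CCC1=C(O)C(=O)c2c(OC)c(OC)cc(OC)c2C1=O | intermediate
12 | 2‑chloro‑3‑ethyl‑5,7,8‑trimethoxynaphthalene‑1,4‑dione | CCC1=C(Cl)C(=O)c2c(OC)c(OC)cc(OC)c2C1=O | intermediate
13 | sodium (2R)‑2‑ethyl‑5,6,8‑trimethoxy‑1‑oxo‑1,2‑dihydronaphthalen‑2‑olate | CC[C@@]1(O[Na])C=Cc2c(OC)c(OC)cc(OC)c2C1=O | intermediate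
14 | 3‑ethyl‑2‑{[(2R)‑2‑ethyl‑5,6,8‑trimethoxy‑1‑oxo‑1,2‑dihydronaphthalen‑2‑yl]oxy}‑5,7,8‑trimethoxynaphthalene‑1,4‑dione | CCC1=C(O[C@]2(CC)C=Cc3c(OC)c(OC)cc(OC)c3C2=O)C(=O)c2c(OC)c(OC)cc(OC)c2C1=O | intermediate
15 | 3‑ethyl‑2‑{[(2S)‑2‑ethyl‑5,6,8‑trimethoxy‑1,3,4‑trioxo‑1,2,3,4‑tetrahydronaphthalen‑2‑yl]oxy}‑5,7,8‑trimethoxynaphthalene‑1,4‑dione | CCC1=C(O[C@]2(CC)C(=O)C(=O)c3c(OC)c(OC)cc(OC)c3C2=O)C(=O)c2c(OC)c(OC)cc(OC)c2C1=O | intermediate
16 | 3‑ethyl‑2‑{[(2S)‑2‑ethyl‑5,6,8‑trihydroxy‑1,3,4‑trioxo‑1,2,3,4‑tetrahydronaphthalen‑2‑yl]oxy}‑5,7,8‑trihydroxynaphthalene‑1,4‑dione | CCC1=C(O[C@]2(CC)C(=O)C(=O)c3c(O)c(O)cc(O)c3C2=O)C(=O)c2c(O)c(O)cc(O)c2C1=O | target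

## Step count and risks

Total: 9 steps. Longest linear sequence: 8 steps (1 → 5 → 7 → 8 → 10 → 11 → 14 → 15 → 16).

**Step 7.** A hindered tertiary alkoxide must add to a donor‑substituted chloroquinone; deprotonation of the quinone ethyl group or an acyloin shift of 13 may win. Fallback: form the C–O bond with the roles reversed, by SN2 at the tertiary carbinol with inversion. It sets out from 7. The benzoin of step 3 is run with the mirror‑image salt, (5aS,10bR)‑2‑(pentafluorophenyl)‑5a,10b‑dihydro‑4H,6H‑indeno[2,1‑b][1,2,4]triazolo[4,3‑d][1,4]oxazin‑2‑ium tetrafluoroborate, to give (2S)‑2‑ethyl‑2‑hydroxy‑5,6,8‑trimethoxy‑3,4‑dihydronaphthalen‑1(2H)‑one F1. Ph2PCl, Et3N and DMAP in THF convert it into (2S)‑2‑ethyl‑5,6,8‑trimethoxy‑1‑oxo‑1,2,3,4‑tetrahydronaphthalen‑2‑yl diphenylphosphinite F2. Mukaiyama oxidation–reduction condensation of F2 with hydroxyquinone 11 and 2,6‑dimethyl‑1,4‑benzoquinone in CH2Cl2 at rt gives, with inversion, 3‑ethyl‑2‑{[(2R)‑2‑ethyl‑5,6,8‑trimethoxy‑1‑oxo‑1,2,3,4‑tetrahydronaphthalen‑2‑yl]oxy}‑5,7,8‑trimethoxynaphthalene‑1,4‑dione F3. DDQ in dioxane as in step 4 then dehydrogenates F3, and the route is rejoined at 14.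

**Step 8.** The one‑pot permanganate oxidation may over‑oxidise the electron‑rich arenes or stop at a ketol that fragments. Fallback: a two‑stage oxidation through an isolated diol, setting out from 14. OsO4 (2 mol %) and N‑methylmorpholine N‑oxide in acetone–water give 3‑ethyl‑2‑{[(2R,3S,4S)‑2‑ethyl‑3,4‑dihydroxy‑5,6,8‑trimethoxy‑1‑oxo‑1,2,3,4‑tetrahydronaphthalen‑2‑yl]oxy}‑5,7,8‑trimethoxynaphthalene‑1,4‑dione F4, the cis‑diol formed anti to the aryloxy group (the other cis‑diol serves equally). Both carbinols are then oxidised at once with DMSO/(CF3CO)2O and Et3N at −78 °C, which leads back to 15.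

**Step 9.** Exhaustive BBr3 treatment may cleave the linking vinylogous ester by bromide addition–elimination. Fallback: a staged deprotection using two different mechanisms, setting out from 15. BCl3 in CH2Cl2 at −78 → −20 °C removes only the four chelation‑activated peri methyl groups, giving 3‑ethyl‑2‑{[(2S)‑2‑ethyl‑5,8‑dihydroxy‑6‑methoxy‑1,3,4‑trioxo‑1,2,3,4‑tetrahydronaphthalen‑2‑yl]oxy}‑5,8‑dihydroxy‑7‑methoxynaphthalene‑1,4‑dione F5. The two remaining methyl ethers are para to a ring carbonyl (vinylogous methyl esters) and are cleaved by SN2 at methyl with LiI in ethyl acetate at 70 °C; the tertiary linking ether cannot react this way, and acidic work‑up gives 16.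

## Further compounds

F1 | step 7 | (2S)‑2‑ethyl‑2‑hydroxy‑5,6,8‑trimethoxy‑3,4‑dihydronaphthalen‑1(2H)‑one | CC[C@]1(O)CCc2c(OC)c(OC)cc(OC)c2C1=O
F2 | step 7 | (2S)‑2‑ethyl‑5,6,8‑trimethoxy‑1‑oxo‑1,2,3,4‑tetrahydronaphthalen‑2‑yl diphenylphosphinite | CC[C@]1(OP(c2ccccc2)c2ccccc2)CCc2c(OC)c(OC)cc(OC)c2C1=O
F3 | step 7 | 3‑ethyl‑2‑{[(2R)‑2‑ethyl‑5,6,8‑trimethoxy‑1‑oxo‑1,2,3,4‑tetrahydronaphthalen‑2‑yl]oxy}‑5,7,8‑trimethoxynaphthalene‑1,4‑dione | CCC1=C(O[C@]2(CC)CCc3c(OC)c(OC)cc(OC)c3C2=O)C(=O)c2c(OC)c(OC)cc(OC)c2C1=O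
F4 | step 8 | 3‑ethyl‑2‑{[(2R,3S,4S)‑2‑ethyl‑3,4‑dihydroxy‑5,6,8‑trimethoxy‑1‑oxo‑1,2,3,4‑tetrahydronaphthalen‑2‑yl]oxy}‑5,7,8‑trimethoxynaphthalene‑1,4‑dione | CCC1=C(O[C@]2(CC)[C@@H](O)[C@@H](O)c3c(OC)c(OC)cc(OC)c3C2=O)C(=O)c2c(OC)c(OC)cc(OC)c2C1=O
F5 | step 9 | 3‑ethyl‑2‑{[(2S)‑2‑ethyl‑5,8‑dihydroxy‑6‑methoxy‑1,3,4‑trioxo‑1,2,3,4‑tetrahydronaphthalen‑2‑yl]oxy}‑5,8‑dihydroxy‑7‑methoxynaphthalene‑1,4‑dione | CCC1=C(O[C@]2(CC)C(=O)C(=O)c3c(O)c(OC)cc(O)c3C2=O)C(=O)c2c(O)c(OC)cc(O)c2C1=O
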